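**Retrosynthetic overview**
1. No ring is formed, because both benzene rings are bought intact. Methyl atratate 1 gives the ring A acid 2, and 3,5-dihydroxy-4-methylbenzoic acid 3 gives the ring B benzylic alcohol 4.
2. The key, fragment-joining disconnection is the benzylic C–O bond of the ester. A carboxylate oxygen of 2 attacks the activated CH2 of 4 (phosphonium salt 5) to give ester 6, so the hindered acyl carbon is never attacked.
3. The last disconnection is the aryl–CO2H bond of ring B. CO2 is placed on 6 through magnesium chelate 7 to give target 8.
4. The CO2H group comes last because a carboxyl ortho to a free or activated CH2–O group collapses to the phthalide. This order removes the need for any protecting group.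

Assumption: the SMILES contains no stereocentre and no stereogenic axis, so the target is achiral and is made as such.

**Route**

Step 1
Reactants: 1 methyl 2,4-dihydroxy-3,6-dimethylbenzoate (methyl atratate)
Product: 2 2,4-dihydroxy-3,6-dimethylbenzoic acid
Conditions: conc. H2SO4, 0 °C → 20 °C, 2 h; then ice–water, filter, dry at rt
Reagents that add atoms: water, O
Why: Unimolecular acid-catalysed acyl–oxygen cleavage (AAc1 ester hydrolysis) is the standard way to open 2,6-disubstituted benzoates that resist saponification, and the cold medium avoids the decarboxylation seen in hot alkali.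

Step 2
Reactants: 3 3,5-dihydroxy-4-methylbenzoic acid
Product: 4 5-(hydroxymethyl)-2-methylbenzene-1,3-diol
Conditions: BH3·THF (3.5 equiv), THF, 0 °C → 40 °C; MeOH quench, co-evaporation
Reagents that add atoms: none
Why: Borane reduction of a carboxylic acid is chemoselective for CO2H, while the phenols only consume hydride and are released again on methanolysis.

Step 3
Reactants: 2 2,4-dihydroxy-3,6-dimethylbenzoic acid (1.3 equiv); 4 5-(hydroxymethyl)-2-methylbenzene-1,3-diol
Product: 6 (3,5-dihydroxy-4-methylphenyl)methyl 2,4-dihydroxy-3,6-dimethylbenzoate, via alkoxyphosphonium carboxylate 5 (not isolated)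
Conditions: PPh3 (1.3 equiv), DIAD (1.3 equiv, slow addition), THF, 0 °C → rt
Reagents that add atoms: none
Why: In this Mitsunobu esterification only the carboxylic acid (pKa about 3–4) protonates the betaine ahead of the four phenols (pKa 8–10), and its carboxylate then displaces Ph3PO from the primary benzylic carbon of 5 by SN2, forming the key C–O bond without attack at the hindered acyl carbon and without creating a stereocentre.

Step 4
Reactants: 6 (3,5-dihydroxy-4-methylphenyl)methyl 2,4-dihydroxy-3,6-dimethylbenzoate
Product: 8 6-{[(2,4-dihydroxy-3,6-dimethylbenzoyl)oxy]methyl}-2,4-dihydroxy-3-methylbenzoic acid (CNP0110620.0), via magnesium salicylate chelate 7 (not isolated)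
Conditions: MgCl2 (anhydrous, 5 equiv), Et3N (10 equiv), CO2 (1 atm), MeCN, 50 °C, 24 h; then cold 1 M HCl
Reagents that add atoms: carbon dioxide, O=C=O
Why: Proposed new method: this is a magnesium-templated soft Kolbe–Schmitt carboxylation in which MgCl2/Et3N converts a ring B phenol into its chloromagnesium phenoxide and divalent magnesium holds CO2 next to the only free ortho carbon (the two such carbons are equivalent, and the carbon between the hydroxyls is blocked by methyl); the C–C bond forms through a six-membered transition state and rearomatisation gives chelate 7, a thermodynamic sink that prevents loss of CO2 and keeps the new carboxylate from displacing the aroate to give the phthalide; ring A stays untouched because its phenoxide charge is drained into the para ester carbonyl; the closest known reaction types are the Kolbe–Schmitt reaction, its methyl magnesium carbonate (MeOMgOCO2Me) variant on resorcinols at about 120 °C, the MgCl2/Et3N/CO2 carboxylation of ketones and the MgCl2/Et3N/paraformaldehyde ortho-formylation of phenols, and none of these has been shown for phenol C–H carboxylation at 1 atm and 50 °C next to a benzylic ester.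

**Compound list**
1 | methyl 2,4-dihydroxy-3,6-dimethylbenzoate | COC(=O)c1c(C)cc(O)c(C)c1O | starting material
2 | 2,4-dihydroxy-3,6-dimethylbenzoic acid | Cc1cc(O)c(C)c(O)c1C(=O)O | intermediate
3 | 3,5-dihydroxy-4-methylbenzoic acid | Cc1c(O)cc(cc1O)C(=O)O | starting material
4 | 5-(hydroxymethyl)-2-methylbenzene-1,3-diol | Cc1c(O)cc(CO)cc1O | intermediate
5 | [(3,5-dihydroxy-4-methylphenyl)methoxy]triphenylphosphonium 2,4-dihydroxy-3,6-dimethylbenzoate | Cc1c(O)cc(CO[P+](c2ccccc2)(c2ccccc2)c2ccccc2)cc1O.Cc1cc(O)c(C)c(O)c1C(=O)[O-] | intermediate
6 | (3,5-dihydroxy-4-methylphenyl)methyl 2,4-dihydroxy-3,6-dimethylbenzoate | Cc1cc(O)c(C)c(O)c1C(=O)OCc1cc(O)c(C)c(O)c1 | intermediate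
7 | magnesium chelate of 8, bound through a carboxylate O and the adjacent phenolate O of ring B | Cc1cc(O)c(C)c(O)c1C(=O)OCc1cc(O)c(C)c2O[Mg]OC(=O)c12 | intermediate
8 | 6-{[(2,4-dihydroxy-3,6-dimethylbenzoyl)oxy]methyl}-2,4-dihydroxy-3-methylbenzoic acid | Cc1cc(O)c(C)c(O)c1C(=O)OCc1cc(O)c(C)c(O)c1C(=O)O | target

Total step count: 4.
Longest linear sequence: 3 steps (1 → 2 → 6 → 8, or 3 → 4 → 6 → 8).

**Steps most likely to fail**

Step 4 (the proposed new step). The chloromagnesium phenoxide may be too weak a carbon nucleophile for CO2 at 50 °C, so that 6 is simply returned, or the crowded acid may lose CO2 on work-up. The fallback uses known chemistry and brings the carbon in at the aldehyde level before oxidising it. Setting out from 6, Vilsmeier–Haack formylation (POCl3, DMF, 0 °C → rt, then aqueous NaOAc) attacks the ester-free, more electron-rich ring B at the same carbon. This gives (2-formyl-3,5-dihydroxy-4-methylphenyl)methyl 2,4-dihydroxy-3,6-dimethylbenzoate F1. Lindgren–Pinnick oxidation (NaClO2, NaH2PO4, sulfamic acid as chlorine scavenger, aqueous dioxane, 0 °C) then converts F1 into the acid, and the fallback comes back to the route at 8.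

Step 3. Phenol O-alkylation could give ethers or oligomers of 4 once the acid runs low. The fallback separates activation from bond formation. Setting out from 4, Appel bromination (CBr4, PPh3, THF, 0 °C) gives 5-(bromomethyl)-2-methylbenzene-1,3-diol F2. F2 is used at once to alkylate the potassium carboxylate of 2 (KHCO3, DMF, rt), where bicarbonate ionises only the CO2H group. The fallback comes back to the route at 6.

Step 1. Ring sulfonation or decarboxylation may erode the yield in H2SO4. The fallback cleaves the O–CH3 bond instead of the acyl–O bond. Setting out from 1, hard-acid/soft-nucleophile dealkylation (AlCl3, EtSH, CH2Cl2, 0 °C → rt, then cold dilute HCl) lets sulfur attack the methyl group of the aluminium-chelated ester by SN2. The fallback comes back to the route at 2 without any new compound.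

**Further compounds**
F1 | step 4 | (2-formyl-3,5-dihydroxy-4-methylphenyl)methyl 2,4-dihydroxy-3,6-dimethylbenzoate | Cc1cc(O)c(C)c(O)c1C(=O)OCc1cc(O)c(C)c(O)c1C=O
F2 | step 3 | 5-(bromomethyl)-2-methylbenzene-1,3-diol | Cc1c(O)cc(CBr)cc1O
F0 | step 1 | none | none
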